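**Plan**

1. Retrosynthesis: the two CH2OH groups go back to esters and the two phenols to benzyl ethers. Ring B is then cut at C1–C2 and at C4–C4a, leaving a bis(4-benzyloxy-3-methoxyphenyl)methyl cation and an itaconyl unit (C2, C3, C4 and both carboxyl carbons).
2. Enabling feature: C1 carries two constitutionally identical 4-oxy-3-methoxyphenyl groups (ring A is one of them), each with its oxygen para to C1, so the cation is symmetric and doubly stabilised. C4a lies para to the C7 methoxy group and is the natural Friedel–Crafts site.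
3. Forward: an aryllithium and O-benzylvanillin give the symmetric benzhydrol, kept as its methyl ether. Itaconic anhydride and (R)-4-benzyloxazolidin-2-one give the N-itaconyl imide.
4. One flask joins them: the benzhydryl cation alkylates the titanium dienolate at its α-carbon (C1–C2), and one aryl ring then adds to the restored acrylate (C4–C4a). This closes ring B, the only ring made.
5. Stereochemistry: C2 comes from the auxiliary; C1 from the choice between the two diastereotopic aryl groups in the ring closure (trans to C2); C3 from base equilibration to the all-trans diester.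
6. Ester reduction and hydrogenolysis of the benzyl ethers finish the synthesis.

Key step: step 5

Remark: locants used throughout are those of the 1-aryltetralin (C1 = diarylmethine carbon, C2 and C3 = carbons bearing the carbon substituents, C4 = benzylic CH2, C4a/C8a = ring fusion); the target is the all-trans (1S,2R,3R) isomer with OH at C6 and OMe at C7.

**Route**

Step 1
Reactants: 1 1-(benzyloxy)-4-bromo-2-methoxybenzene; 2 4-(benzyloxy)-3-methoxybenzaldehyde
Product: 4 bis[4-(benzyloxy)-3-methoxyphenyl]methanol, via aryllithium 3 (not isolated)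
Conditions: n-BuLi, THF, −78 °C; then 2, −78 → 0 °C; H2O
Reagents that add atoms: none
Why: Bromine–lithium exchange gives the aryllithium, which adds to the aldehyde (1,2-addition of an organolithium to a carbonyl group); the carbinol carbon bears two identical aryl groups and is not a stereocentre.

Step 2
Reactants: 4 bis[4-(benzyloxy)-3-methoxyphenyl]methanol
Product: 5 4,4'-(methoxymethylene)bis[1-(benzyloxy)-2-methoxybenzene]
Conditions: MeOH/CH2Cl2, camphorsulfonic acid (cat.), 23 °C; Et3N (cat.) quench
Reagents that add atoms: methanol, CO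
Why: SN1 etherification, in which the doubly para-alkoxy-stabilised benzhydryl cation forms under mild acid and is trapped by methanol, should give a bench-stable cation precursor for step 5.

Step 3
Reactants: 6 (4R)-4-benzyl-1,3-oxazolidin-2-one; 7 itaconic anhydride
Product: 9 4-[(4R)-4-benzyl-2-oxo-1,3-oxazolidin-3-yl]-2-methylidene-4-oxobutanoic acid, via N-lithiooxazolidinone 8 (not isolated)
Conditions: n-BuLi, THF, −78 °C; then 7, −78 → −20 °C; aq. HCl
Reagents that add atoms: none
Why: N-Acylation of the lithiated oxazolidinone by ring opening of the cyclic anhydride should occur at the unconjugated, CH2-bound carbonyl, which is the more electrophilic and less hindered one, as in alcoholysis and aminolysis of itaconic anhydride.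

Step 4
Reactants: 9 4-[(4R)-4-benzyl-2-oxo-1,3-oxazolidin-3-yl]-2-methylidene-4-oxobutanoic acid
Product: 10 methyl 4-[(4R)-4-benzyl-2-oxo-1,3-oxazolidin-3-yl]-2-methylidene-4-oxobutanoate
Conditions: Me3SiCHN2, PhMe/MeOH, 0 °C
Reagents that add atoms: trimethylsilyldiazomethane, C[Si](C)(C)C=[N+]=[N-]
Why: Esterification of a carboxylic acid with a diazoalkane is neutral and fast, which avoids base-induced migration of the exocyclic double bond into conjugation with the imide.

Step 5
Reactants: 10 methyl 4-[(4R)-4-benzyl-2-oxo-1,3-oxazolidin-3-yl]-2-methylidene-4-oxobutanoate; 5 4,4'-(methoxymethylene)bis[1-(benzyloxy)-2-methoxybenzene]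
Product: 13 (4R)-4-benzyl-3-{[(1S,2R,3S)-6-(benzyloxy)-1-[4-(benzyloxy)-3-methoxyphenyl]-7-methoxy-3-(methoxycarbonyl)-1,2,3,4-tetrahydronaphthalen-2-yl]carbonyl}-1,3-oxazolidin-2-one, via TiCl3 dienolate 11 (not isolated), via acyclic imide 12 (not isolated)
Conditions: TiCl4 (1.1 equiv), i-Pr2NEt (1.1 equiv), CH2Cl2, −78 → −40 °C; then 5 (1.1 equiv), TiCl4 (1.5 equiv), −78 → 0 °C (23 °C if needed); H2O
Reagents that add atoms: none
Why: Proposed new method: TiCl4/i-Pr2NEt should convert 10 into the chelated Z-chlorotitanium dienolate 11, and the second charge of TiCl4 should ionise 5 to the bis(4-benzyloxy-3-methoxyphenyl)methyl cation, which 11 captures at its α-carbon to form C1–C2 and restore the acrylate in 12; the closest known reaction type for this half is the SN1-type alkylation of titanium enolates of N-acyloxazolidinones with diarylmethyl ethers, and α-capture is the normal course of itaconate-type metal dienolates. In TiCl4-bound 12 the acrylate CH2 is the only electrophilic carbon, so the ring carbon para to the methoxy group of the nearer aryl group should add to it and form C4–C4a in a 6-endo-trig Friedel–Crafts conjugate addition (closest known type: acid-promoted intramolecular hydroarylation of acrylates), which closes ring B as a formal [3+3] annulation, after which the ester enolate is protonated by the ammonium salt. C2 is set by the auxiliary, whose benzyl group shields one face of the chelated enolate so that the (R)-auxiliary gives (R)-C2. C1 is not stereogenic until the ring closes, because its two aryl groups are identical; in the conformer of 12 that places the benzhydryl H between the two large groups on C2, only the aryl group gauche to the acrylate can reach the CH2, and its closure leaves the other aryl group trans to the C2 acyl group, that is (S)-C1. C3 arises by protonation anti to the C2 substituent, which is expected to give the cis ester, and is corrected in step 6 (the 3-epimer would serve equally). The step needs α- over γ-alkylation (chelated metal dienolate), six- over five-membered closure (polarity of the acrylate) and attack para rather than ortho to OMe (less hindered and electronically preferred), and any 1,2-cis isomer has to be removed here by chromatography because step 6 would carry it into the enantiomeric series.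

Step 6
Reactants: 13 (4R)-4-benzyl-3-{[(1S,2R,3S)-6-(benzyloxy)-1-[4-(benzyloxy)-3-methoxyphenyl]-7-methoxy-3-(methoxycarbonyl)-1,2,3,4-tetrahydronaphthalen-2-yl]carbonyl}-1,3-oxazolidin-2-one
Product: 14 dimethyl (1S,2R,3R)-6-(benzyloxy)-1-[4-(benzyloxy)-3-methoxyphenyl]-7-methoxy-1,2,3,4-tetrahydronaphthalene-2,3-dicarboxylate
Conditions: NaOMe (3 equiv), MeOH/THF, 0 °C → reflux; AcOH
Reagents that add atoms: sodium methoxide in methanol, [Na+].[O-]C
Why: Alkoxide transacylation of the N-acyloxazolidinone releases the auxiliary, and methoxide-mediated enolisation should equilibrate the two ester-bearing carbons to the all-trans, all-pseudoequatorial diester (the thermodynamic isomer of 1-aryltetralin-2,3-dicarboxylates), so that C3 becomes R while C1, which cannot epimerise, holds the absolute configuration.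

Step 7
Reactants: 14 dimethyl (1S,2R,3R)-6-(benzyloxy)-1-[4-(benzyloxy)-3-methoxyphenyl]-7-methoxy-1,2,3,4-tetrahydronaphthalene-2,3-dicarboxylate
Product: 15 [(1S,2R,3R)-6-(benzyloxy)-1-[4-(benzyloxy)-3-methoxyphenyl]-7-methoxy-1,2,3,4-tetrahydronaphthalene-2,3-diyl]dimethanol
Conditions: LiAlH4, THF, 0 → 23 °C; aqueous work-up
Reagents that add atoms: none
Why: Hydride reduction of both methyl esters to primary alcohols touches no stereocentre and leaves the benzyl ethers intact.

Step 8
Reactants: 15 [(1S,2R,3R)-6-(benzyloxy)-1-[4-(benzyloxy)-3-methoxyphenyl]-7-methoxy-1,2,3,4-tetrahydronaphthalene-2,3-diyl]dimethanol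
Product: 16 (1S,2R,3R)-1-(4-hydroxy-3-methoxyphenyl)-2,3-bis(hydroxymethyl)-7-methoxy-1,2,3,4-tetrahydronaphthalen-6-ol
Conditions: H2 (1 atm), 10% Pd/C, EtOAc/MeOH, 23 °C
Reagents that add atoms: none
Why: Hydrogenolysis of the two aryl benzyl ethers over palladium should free both phenols, while the diarylmethine C–H, the ring C–C bonds and the primary alcohols are inert.

**Compound list**

1 | 1-(benzyloxy)-4-bromo-2-methoxybenzene | COc1cc(Br)ccc1OCc1ccccc1 | starting material
2 | 4-(benzyloxy)-3-methoxybenzaldehyde | COc1cc(C=O)ccc1OCc1ccccc1 | starting material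
3 | [4-(benzyloxy)-3-methoxyphenyl]lithium | [Li]c1ccc(OCc2ccccc2)c(OC)c1 | intermediate
4 | bis[4-(benzyloxy)-3-methoxyphenyl]methanol | COc1cc(C(O)c2ccc(OCc3ccccc3)c(OC)c2)ccc1OCc1ccccc1 | intermediate
5 | 4,4'-(methoxymethylene)bis[1-(benzyloxy)-2-methoxybenzene] | COC(c1ccc(OCc2ccccc2)c(OC)c1)c1ccc(OCc2ccccc2)c(OC)c1 | intermediate
6 | (4R)-4-benzyl-1,3-oxazolidin-2-one | O=C1N[C@H](Cc2ccccc2)CO1 | starting material
7 | itaconic anhydride (3-methylideneoxolane-2,5-dione) | C=C1CC(=O)OC1=O | starting material
8 | N-lithio-(4R)-4-benzyl-1,3-oxazolidin-2-one | [Li]N1C(=O)OC[C@H]1Cc1ccccc1 | intermediate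
9 | 4-[(4R)-4-benzyl-2-oxo-1,3-oxazolidin-3-yl]-2-methylidene-4-oxobutanoic acid | OC(=O)C(=C)CC(=O)N1C(=O)OC[C@H]1Cc1ccccc1 | intermediate
10 | methyl 4-[(4R)-4-benzyl-2-oxo-1,3-oxazolidin-3-yl]-2-methylidene-4-oxobutanoate | COC(=O)C(=C)CC(=O)N1C(=O)OC[C@H]1Cc1ccccc1 | intermediate
11 | trichlorotitanium (Z)-dienolate of 10 | COC(=O)C(=C)/C=C(\O[Ti](Cl)(Cl)Cl)N1C(=O)OC[C@H]1Cc1ccccc1 | intermediate
12 | methyl (3R)-3-{[(4R)-4-benzyl-2-oxo-1,3-oxazolidin-3-yl]carbonyl}-4,4-bis[4-(benzyloxy)-3-methoxyphenyl]-2-methylidenebutanoate | C=C(C(=O)OC)[C@@H](C(c1ccc(OCc2ccccc2)c(OC)c1)c1ccc(OCc2ccccc2)c(OC)c1)C(=O)N1C(=O)OC[C@H]1Cc1ccccc1 | intermediate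
13 | (4R)-4-benzyl-3-{[(1S,2R,3S)-6-(benzyloxy)-1-[4-(benzyloxy)-3-methoxyphenyl]-7-methoxy-3-(methoxycarbonyl)-1,2,3,4-tetrahydronaphthalen-2-yl]carbonyl}-1,3-oxazolidin-2-one | COc1cc([C@H]2c3cc(OC)c(OCc4ccccc4)cc3C[C@H](C(=O)OC)[C@@H]2C(=O)N2C(=O)OC[C@H]2Cc2ccccc2)ccc1OCc1ccccc1 | intermediate
14 | dimethyl (1S,2R,3R)-6-(benzyloxy)-1-[4-(benzyloxy)-3-methoxyphenyl]-7-methoxy-1,2,3,4-tetrahydronaphthalene-2,3-dicarboxylate | COc1cc([C@H]2c3cc(OC)c(OCc4ccccc4)cc3C[C@@H](C(=O)OC)[C@@H]2C(=O)OC)ccc1OCc1ccccc1 | intermediate
15 | [(1S,2R,3R)-6-(benzyloxy)-1-[4-(benzyloxy)-3-methoxyphenyl]-7-methoxy-1,2,3,4-tetrahydronaphthalene-2,3-diyl]dimethanol | COc1cc([C@H]2c3cc(OC)c(OCc4ccccc4)cc3C[C@@H](CO)[C@@H]2CO)ccc1OCc1ccccc1 | intermediate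
16 | (1S,2R,3R)-1-(4-hydroxy-3-methoxyphenyl)-2,3-bis(hydroxymethyl)-7-methoxy-1,2,3,4-tetrahydronaphthalen-6-ol, also named (5S,6R,7R)-5-(4-hydroxy-3-methoxyphenyl)-6,7-bis(hydroxymethyl)-3-methoxy-5,6,7,8-tetrahydronaphthalen-2-ol | COc1cc([C@H]2c3cc(OC)c(O)cc3C[C@@H](CO)[C@@H]2CO)ccc1O | target

**Step count and risks**

Total step count: 8. Longest linear sequence: 6 steps (steps 1, 2, 5, 6, 7, 8 or steps 3, 4, 5, 6, 7, 8).

Steps most likely to fail:

1. Step 5. The ring closure may stall at the acyclic stage because TiCl4 activates the acrylate too weakly for the Friedel–Crafts addition, or the dienolate may be captured at its terminal carbon instead of its α-carbon. The fallback separates the two bond formations with known chemistry; it sets out from 4 and 10 and returns at 13. Acetyl chloride converts 4 into chlorobis[4-(benzyloxy)-3-methoxyphenyl]methane F1. Compound 10 is deprotonated with NaN(SiMe3)2 in THF at −78 °C to the sodium dienolate F2, which is alkylated at its α-carbon by F1 (alkylation of a sodium N-acyloxazolidinone enolate with a reactive halide, same facial sense) to give 12, now isolated. Compound 12 is then closed to 13 with CF3SO3H in CH2Cl2 at 0 °C (Brønsted-superacid hydroarylation of an acrylate).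

2. Step 6. Methoxide may attack the ring carbonyl of the oxazolidinone in this hindered imide and open the auxiliary instead of releasing it, or the equilibration at C3 may remain incomplete. The fallback sets out from 13 and returns at 14. LiOH/H2O2 in THF/H2O at 0 °C cleaves the exocyclic acyl group selectively to give (1S,2R,3S)-6-(benzyloxy)-1-[4-(benzyloxy)-3-methoxyphenyl]-7-methoxy-3-(methoxycarbonyl)-1,2,3,4-tetrahydronaphthalene-2-carboxylic acid F3. Me3SiCHN2 gives the 2,3-cis dimethyl ester F4, dimethyl (1S,2R,3S)-6-(benzyloxy)-1-[4-(benzyloxy)-3-methoxyphenyl]-7-methoxy-1,2,3,4-tetrahydronaphthalene-2,3-dicarboxylate. NaOMe in MeOH at reflux then only has to epimerise C3 to reach 14.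

3. Step 3. The lithiated oxazolidinone may attack the conjugated carbonyl of the anhydride, or the basic medium may shift the exocyclic double bond into the chain before or after acylation. The fallback builds the methylene group last; it sets out from 6 (through 8) and returns at 10, bypassing 9 and step 4. Compound 8 is acylated with bromoacetyl bromide to give (4R)-4-benzyl-3-(bromoacetyl)-1,3-oxazolidin-2-one F5. The sodium salt of methyl (diethoxyphosphoryl)acetate displaces bromide to give methyl 4-[(4R)-4-benzyl-2-oxo-1,3-oxazolidin-3-yl]-2-(diethoxyphosphoryl)-4-oxobutanoate F6 (mixture of epimers at the phosphorus-bearing carbon). Horner–Wadsworth–Emmons olefination of F6 with aqueous formaldehyde and K2CO3 at 23 °C then gives 10 with the double bond fixed in the exocyclic position.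

**Further compounds**

F1 | step 5 | chlorobis[4-(benzyloxy)-3-methoxyphenyl]methane | ClC(c1ccc(OCc2ccccc2)c(OC)c1)c1ccc(OCc2ccccc2)c(OC)c1
F2 | step 5 | sodium (Z)-dienolate of 10 | COC(=O)C(=C)/C=C(\[O-])N1C(=O)OC[C@H]1Cc1ccccc1.[Na+]
F3 | step 6 | (1S,2R,3S)-6-(benzyloxy)-1-[4-(benzyloxy)-3-methoxyphenyl]-7-methoxy-3-(methoxycarbonyl)-1,2,3,4-tetrahydronaphthalene-2-carboxylic acid | COc1cc([C@H]2c3cc(OC)c(OCc4ccccc4)cc3C[C@H](C(=O)OC)[C@@H]2C(=O)O)ccc1OCc1ccccc1
F4 | step 6 | dimethyl (1S,2R,3S)-6-(benzyloxy)-1-[4-(benzyloxy)-3-methoxyphenyl]-7-methoxy-1,2,3,4-tetrahydronaphthalene-2,3-dicarboxylate | COc1cc([C@H]2c3cc(OC)c(OCc4ccccc4)cc3C[C@H](C(=O)OC)[C@@H]2C(=O)OC)ccc1OCc1ccccc1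
F5 | step 3 | (4R)-4-benzyl-3-(bromoacetyl)-1,3-oxazolidin-2-one | BrCC(=O)N1C(=O)OC[C@H]1Cc1ccccc1
F6 | step 3 | methyl 4-[(4R)-4-benzyl-2-oxo-1,3-oxazolidin-3-yl]-2-(diethoxyphosphoryl)-4-oxobutanoate | CCOP(=O)(OCC)C(CC(=O)N1C(=O)OC[C@H]1Cc1ccccc1)C(=O)OC
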